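**Strategy.** Numbering the bicyclo[3.2.1]octene core C1 (OMe bridgehead), C2 (CHOAc), C3 (=C–OMe), C4, C5 (allyl bridgehead), C6, C7, C8 (bridging C=O), the six-membered ring holds C8 and C3 in a 1,4-relationship, both at carbonyl oxidation level, so one temporary oxygen atom can tie them. The route rests on an intramolecular carbonyl-ylide [3+2] cycloaddition: a rhodium carbene at C8 is trapped by the C3 ester carbonyl and the five-membered ylide adds across the tethered C1=C2 enol acetate, forming C8–C1 and C3–C2 and closing both carbocycles from an open chain. That chain, carrying the C5/C6/C7 stereotriad, comes from oxidative cleavage of a cyclohexene.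

Key step: step 11

Remark: in compounds 12–18 the carbons that become C1 and C2 carry stereocentres that are erased later (C1 becomes sp2 in 19, C2 is re-set in step 14), so the isomer drawn is simply the expected one; the (R)-configured organocatalyst in step 1 is assumed to give the (S)-enone by the usual shielding model.

**Step 1**
Reactants: 1 tert-butyl 3-oxobutanoate; 2 (E)-but-2-enal
Product: 5 (S)-5-methylcyclohex-2-en-1-one, via Michael adduct 3 (not isolated), via cyclic keto ester 4 (not isolated)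
Conditions: (R)-2-[bis(3,5-bis(trifluoromethyl)phenyl)(trimethylsilyloxy)methyl]pyrrolidine (10 mol%), neat, rt; then p-TsOH·H2O (20 mol%), toluene, 80 °C
Reagents that add atoms: none
Why: Iminium-catalysed Michael addition of the β-keto ester to the enal, then acid-mediated intramolecular aldol condensation, tert-butyl ester cleavage and decarboxylation (organocatalytic Robinson-type cyclohexenone synthesis); the catalyst shields one face of the iminium ion and so sets the methyl-bearing centre (later C6) as S.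

**Step 2**
Reactants: 5 (S)-5-methylcyclohex-2-en-1-one; 6 allyl bromide
Product: 7 (5S,6R)-5-methyl-6-(prop-2-en-1-yl)cyclohex-2-en-1-one
Conditions: LiN(i-Pr)2, THF, −78 °C; then 6, DMPU, −78 → −20 °C
Reagents that add atoms: allyl bromide (6), C=CCBr
Why: Kinetic α'-deprotonation gives the cross-conjugated lithium enolate, which is C-allylated (enolate alkylation) anti to the adjacent methyl group; this centre is enolised again in step 3.

**Step 3**
Reactants: 7 (5S,6R)-5-methyl-6-(prop-2-en-1-yl)cyclohex-2-en-1-one; 8 methyl bromoacetate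
Product: 9 methyl 2-[(1R,6S)-6-methyl-2-oxo-1-(prop-2-en-1-yl)cyclohex-3-en-1-yl]acetate
Conditions: LiN(i-Pr)2, THF, −78 °C; then 8, DMPU, −78 → 0 °C
Reagents that add atoms: methyl bromoacetate (8), COC(=O)CBr
Why: A second α'-enolate alkylation creates the quaternary centre (later C5): the electrophile approaches anti to the vicinal methyl group, so CH2CO2Me ends trans and allyl cis to methyl, as C5/C6 require.

**Step 4**
Reactants: 9 methyl 2-[(1R,6S)-6-methyl-2-oxo-1-(prop-2-en-1-yl)cyclohex-3-en-1-yl]acetate; 10 5-bromo-1,2,3-trimethoxybenzene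
Product: 11 methyl 2-[(1R,5R,6S)-6-methyl-2-oxo-1-(prop-2-en-1-yl)-5-(3,4,5-trimethoxyphenyl)cyclohex-3-en-1-yl]acetate
Conditions: Pd(OAc)2 (5 mol%), P(t-Bu)3·HBF4 (10 mol%), Cs2CO3, 1,4-dioxane, 100 °C
Reagents that add atoms: 5-bromo-1,2,3-trimethoxybenzene (10), COc1cc(Br)cc(OC)c1OC
Why: Palladium-catalysed γ-arylation of the enone through its dienolate (the α'-carbon is quaternary, so only the γ-CH2 is deprotonated); the aryl group enters anti to the vicinal methyl group and the epimerisable centre (later C7) should settle trans-diequatorial.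

**Step 5**
Reactants: 11 methyl 2-[(1R,5R,6S)-6-methyl-2-oxo-1-(prop-2-en-1-yl)-5-(3,4,5-trimethoxyphenyl)cyclohex-3-en-1-yl]acetate
Product: 12 the 3,4-epoxide of 11 (epoxide trans to the aryl group)
Conditions: t-BuOOH, DBU, CH2Cl2, 0 °C → rt
Reagents that add atoms: tert-butyl hydroperoxide, CC(C)(C)OO
Why: Weitz–Scheffer nucleophilic epoxidation attacks only the electron-poor enone double bond and leaves the allyl group; the hydroperoxide should add anti to the neighbouring aryl group.

**Step 6**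
Reactants: 12 the 3,4-epoxide of 11
Product: 14 methyl 2-[4-hydroxy-6-methyl-1-(prop-2-en-1-yl)-5-(3,4,5-trimethoxyphenyl)cyclohex-2-en-1-yl]acetate (OH trans to aryl; other centres as in 11), via epoxy hydrazone 13 (not isolated)
Conditions: N2H4·H2O, AcOH (cat.), MeOH, 0 °C → rt
Reagents that add atoms: none
Why: Wharton transposition: the epoxy hydrazone loses nitrogen to give the transposed allylic alcohol, placing oxygen on the future C1 and the ring double bond at C2=C8; the carbinol keeps the epoxide C–O configuration.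

**Step 7**
Reactants: 14 the transposed allylic alcohol
Product: 15 the 2,3-epoxide of 14 (epoxide syn to OH)
Conditions: VO(acac)2 (5 mol%), t-BuOOH, CH2Cl2, 0 °C → rt
Reagents that add atoms: tert-butyl hydroperoxide, CC(C)(C)OO
Why: Hydroxyl-directed vanadium-catalysed epoxidation delivers oxygen syn to the allylic alcohol and ignores the isolated allyl double bond.

**Step 8**
Reactants: 15 the syn epoxy alcohol
Product: 16 the methyl ether of 15
Conditions: NaH, MeI, THF, 0 °C → rt
Reagents that add atoms: iodomethane, CI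
Why: Williamson methylation installs the future C1 methoxy group; the syn epoxy alkoxide cannot undergo Payne rearrangement, which needs backside attack.

**Step 9**
Reactants: 16 the epoxy methyl ether
Product: 18 methyl (3R,4S,5R,6R)-3-formyl-6-methoxy-4-methyl-7-oxo-3-(prop-2-en-1-yl)-5-(3,4,5-trimethoxyphenyl)heptanoate, via vicinal diol 17 (not isolated)
Conditions: H5IO6, THF/H2O, 0 °C → rt
Reagents that add atoms: water, O
Why: Periodic acid hydrolyses the epoxide to the vicinal diol and cleaves it (Malaprade glycol cleavage), opening the ring between C2 and C8 to two aldehydes without touching the allyl group; no stereocentre is formed.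

**Step 10**
Reactants: 18 the dialdehyde
Product: 19 methyl (3R,4S,5R,6Z)-7-acetoxy-3-formyl-6-methoxy-4-methyl-3-(prop-2-en-1-yl)-5-(3,4,5-trimethoxyphenyl)hept-6-enoate
Conditions: Ac2O, Et3N, DMAP (cat.), CH2Cl2, rt
Reagents that add atoms: acetic anhydride, CC(=O)OC(C)=O
Why: Only the α-methoxy aldehyde (C2) can enolise, the neopentyl aldehyde at C8 has no α-hydrogen, so O-acetylation of the enol gives the enol acetate chemoselectively; the Z isomer is expected but the geometry is not relied on.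

**Step 11**
Reactants: 19 the aldehyde enol acetate
Product: 23 5-allyl-1,3-dimethoxy-6-methyl-7-(3,4,5-trimethoxyphenyl)-3,8-epoxybicyclo[3.2.1]octan-2-yl acetate (acetoxy syn to the oxygen bridge; C5 R, C6 S, C7 R), via tosylhydrazone 20 (not isolated), via diazoalkane 21 (not isolated), via carbonyl ylide 22 (not isolated)
Conditions: TsNHNH2, THF, 4 Å MS, rt; NaH, 0 °C; then Rh2(OAc)4 (2 mol%), BnEt3NCl (10 mol%), 1,4-dioxane, 90 °C
Reagents that add atoms: none
Why: Condensation and Bamford–Stevens fragmentation of the hydrazone salt release diazoalkane 21, which Rh2(OAc)4 turns into a carbene at C8 (no β-hydrogen, C5 being quaternary); the C3 ester carbonyl oxygen closes onto it to give the five-membered 2-methoxy carbonyl ylide 22, which adds across the tethered C1=C2 bond in a concerted suprafacial [3+2] cycloaddition, forming C8–C1 and C3–C2. The closest known reaction type is the tandem rhodium-carbenoid cyclisation/carbonyl-ylide cycloaddition of diazo carbonyl compounds (Padwa), here fed by a tosylhydrazone salt. The cyclopentane (C8–C5–C6–C7–C1) closes in the exo mode dictated by the three-atom tether, and the cyclohexane (C8–C1–C2–C3–C4–C5) closes with it as the carbocyclic part of the 7-oxanorbornane. C1 is fixed by the tether, which can only span the endo positions of C1 and C5 and so places OMe exo; C8 and C3 are bridgeheads and follow; C2 is fixed by the Z-alkene geometry (OAc syn to the oxygen bridge, corrected in steps 13–14), and C5, C6, C7 are untouched. The step needs ylide formation to beat cyclopropanation of the enol acetate and needs the C8–C1/C3–C2 regiochemistry: the first is secured by five-membered closure onto the Lewis-basic carbonyl next to the carbene and by the weakly nucleophilic enol acetate, the second by the tether length.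

**Step 12**
Reactants: 23 the oxygen-bridged cycloadduct
Product: 25 (1R,2S,5S,6S,7R,8R)-1,3-dimethoxy-6-methyl-5-(prop-2-en-1-yl)-7-(3,4,5-trimethoxyphenyl)bicyclo[3.2.1]oct-3-ene-2,8-diol, via silyl ether 24 (not isolated)
Conditions: TMSOTf, i-Pr2NEt, CH2Cl2, −78 → 0 °C; then K2CO3, MeOH, rt
Reagents that add atoms: none
Why: Gassman-type conversion of a ketal into an enol ether: TMSOTf ionises the strained bridging C3–O bond, the amine removes a proton from the less hindered C4 to give the C3=C4 methyl enol ether, and methanolysis then cleaves the silyl ether and the acetate; an acetoxonium ion from participation of the C2 acetate should revert and drain through the same elimination.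

**Step 13**
Reactants: 25 the diol
Product: 26 (1R,5S,6S,7R)-1,3-dimethoxy-6-methyl-5-(prop-2-en-1-yl)-7-(3,4,5-trimethoxyphenyl)bicyclo[3.2.1]oct-3-ene-2,8-dione
Conditions: Dess–Martin periodinane, NaHCO3, CH2Cl2, rt
Reagents that add atoms: none
Why: Dess–Martin oxidation of both secondary alcohols gives the C8 ketone and the C2 enone and erases the wrong C2 configuration.

**Step 14**
Reactants: 26 the enedione
Product: 27 (1S,2R,5S,6S,7R)-2-hydroxy-1,3-dimethoxy-6-methyl-5-(prop-2-en-1-yl)-7-(3,4,5-trimethoxyphenyl)bicyclo[3.2.1]oct-3-en-8-one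
Conditions: NaBH4, CeCl3·7H2O, MeOH, −78 °C
Reagents that add atoms: none
Why: Luche 1,2-reduction should select the conjugated C2 carbonyl over the doubly neopentyl C8 ketone; hydride attacks the face syn to the C8 bridge, away from the endo aryl group on C7, which sets C2 as R.

**Step 15**
Reactants: 27 the allylic alcohol
Product: 28 (1S,2R,5S,6S,7R)-1,3-dimethoxy-6-methyl-8-oxo-5-(prop-2-en-1-yl)-7-(3,4,5-trimethoxyphenyl)bicyclo[3.2.1]oct-3-en-2-yl acetate
Conditions: Ac2O, pyridine, DMAP (cat.), CH2Cl2, rt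
Reagents that add atoms: acetic anhydride, CC(=O)OC(C)=O
Why: DMAP-catalysed acetylation of the secondary alcohol gives the target without touching any stereocentre.

**Compound list**

1 | tert-butyl 3-oxobutanoate | CC(=O)CC(=O)OC(C)(C)C | starting material
2 | (E)-but-2-enal | C/C=C/C=O | starting material
3 | tert-butyl (3S)-2-acetyl-3-methyl-5-oxopentanoate (C2 epimers) | CC(=O)C(C(=O)OC(C)(C)C)[C@@H](C)CC=O | intermediate
4 | tert-butyl (6S)-6-methyl-2-oxocyclohex-3-ene-1-carboxylate (C1 epimers) | O=C1C=CC[C@H](C)C1C(=O)OC(C)(C)C | intermediate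
5 | (S)-5-methylcyclohex-2-en-1-one | O=C1C=CC[C@H](C)C1 | intermediate
6 | allyl bromide | C=CCBr | starting material
7 | (5S,6R)-5-methyl-6-(prop-2-en-1-yl)cyclohex-2-en-1-one | O=C1C=CC[C@H](C)[C@H]1CC=C | intermediate
8 | methyl bromoacetate | COC(=O)CBr | starting material
9 | methyl 2-[(1R,6S)-6-methyl-2-oxo-1-(prop-2-en-1-yl)cyclohex-3-en-1-yl]acetate | O=C1C=CC[C@H](C)[C@@]1(CC=C)CC(=O)OC | intermediate
10 | 5-bromo-1,2,3-trimethoxybenzene | COc1cc(Br)cc(OC)c1OC | starting material
11 | methyl 2-[(1R,5R,6S)-6-methyl-2-oxo-1-(prop-2-en-1-yl)-5-(3,4,5-trimethoxyphenyl)cyclohex-3-en-1-yl]acetate | O=C1C=C[C@@H](c2cc(OC)c(OC)c(OC)c2)[C@H](C)[C@@]1(CC=C)CC(=O)OC | intermediate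
12 | 3,4-epoxide of 11, epoxide trans to aryl | O=C1[C@@H]2O[C@@H]2[C@@H](c2cc(OC)c(OC)c(OC)c2)[C@H](C)[C@@]1(CC=C)CC(=O)OC | intermediate
13 | hydrazone of epoxy ketone 12 | NN=C1[C@@H]2O[C@@H]2[C@@H](c2cc(OC)c(OC)c(OC)c2)[C@H](C)[C@@]1(CC=C)CC(=O)OC | intermediate
14 | methyl 2-[4-hydroxy-6-methyl-1-(prop-2-en-1-yl)-5-(3,4,5-trimethoxyphenyl)cyclohex-2-en-1-yl]acetate, OH trans to aryl | O[C@H]1C=C[C@](CC=C)(CC(=O)OC)[C@@H](C)[C@@H]1c1cc(OC)c(OC)c(OC)c1 | intermediate
15 | 2,3-epoxide of 14, syn to OH | O[C@H]1[C@H]2O[C@H]2[C@](CC=C)(CC(=O)OC)[C@@H](C)[C@@H]1c1cc(OC)c(OC)c(OC)c1 | intermediate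
16 | methyl ether of 15 | CO[C@H]1[C@H]2O[C@H]2[C@](CC=C)(CC(=O)OC)[C@@H](C)[C@@H]1c1cc(OC)c(OC)c(OC)c1 | intermediate
17 | vicinal diol from hydrolysis of 16 (diol centres not defined, both are cleaved) | CO[C@H]1C(O)C(O)[C@](CC=C)(CC(=O)OC)[C@@H](C)[C@@H]1c1cc(OC)c(OC)c(OC)c1 | intermediate
18 | methyl (3R,4S,5R,6R)-3-formyl-6-methoxy-4-methyl-7-oxo-3-(prop-2-en-1-yl)-5-(3,4,5-trimethoxyphenyl)heptanoate | O=C[C@](CC=C)(CC(=O)OC)[C@@H](C)[C@H](c1cc(OC)c(OC)c(OC)c1)[C@@H](OC)C=O | intermediate
19 | methyl (3R,4S,5R,6Z)-7-acetoxy-3-formyl-6-methoxy-4-methyl-3-(prop-2-en-1-yl)-5-(3,4,5-trimethoxyphenyl)hept-6-enoate | O=C[C@](CC=C)(CC(=O)OC)[C@@H](C)[C@H](c1cc(OC)c(OC)c(OC)c1)/C(OC)=C/OC(C)=O | intermediate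
20 | N-tosylhydrazone of aldehyde 19 | Cc1ccc(cc1)S(=O)(=O)N/N=C/[C@](CC=C)(CC(=O)OC)[C@@H](C)[C@H](c1cc(OC)c(OC)c(OC)c1)/C(OC)=C/OC(C)=O | intermediate
21 | diazoalkane from 20 | [N-]=[N+]=C[C@](CC=C)(CC(=O)OC)[C@@H](C)[C@H](c1cc(OC)c(OC)c(OC)c1)/C(OC)=C/OC(C)=O | intermediate
22 | cyclic carbonyl ylide (2-methoxy-4,4-disubstituted oxolan-1-ium-5-ide) | [CH-]1[O+]=C(OC)C[C@]1(CC=C)[C@@H](C)[C@H](c1cc(OC)c(OC)c(OC)c1)/C(OC)=C/OC(C)=O | intermediate
23 | 5-allyl-1,3-dimethoxy-6-methyl-7-(3,4,5-trimethoxyphenyl)-3,8-epoxybicyclo[3.2.1]octan-2-yl acetate, acetoxy syn to the oxygen bridge | C=CC[C@]12C[C@@]3(OC)[C@H](OC(C)=O)[C@](OC)([C@@H]1O3)[C@@H](c1cc(OC)c(OC)c(OC)c1)[C@@H]2C | intermediate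
24 | 8-O-trimethylsilyl enol ether acetate (ring-opened 23) | C=CC[C@]12C=C(OC)[C@H](OC(C)=O)[C@](OC)([C@@H]1O[Si](C)(C)C)[C@@H](c1cc(OC)c(OC)c(OC)c1)[C@@H]2C | intermediate
25 | (1R,2S,5S,6S,7R,8R)-1,3-dimethoxy-6-methyl-5-(prop-2-en-1-yl)-7-(3,4,5-trimethoxyphenyl)bicyclo[3.2.1]oct-3-ene-2,8-diol | C=CC[C@]12C=C(OC)[C@H](O)[C@](OC)([C@@H]1O)[C@@H](c1cc(OC)c(OC)c(OC)c1)[C@@H]2C | intermediate
26 | (1R,5S,6S,7R)-1,3-dimethoxy-6-methyl-5-(prop-2-en-1-yl)-7-(3,4,5-trimethoxyphenyl)bicyclo[3.2.1]oct-3-ene-2,8-dione | C=CC[C@]12C=C(OC)C(=O)[C@](OC)(C1=O)[C@@H](c1cc(OC)c(OC)c(OC)c1)[C@@H]2C | intermediate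
27 | (1S,2R,5S,6S,7R)-2-hydroxy-1,3-dimethoxy-6-methyl-5-(prop-2-en-1-yl)-7-(3,4,5-trimethoxyphenyl)bicyclo[3.2.1]oct-3-en-8-one | C=CC[C@]12C=C(OC)[C@@H](O)[C@](OC)(C1=O)[C@@H](c1cc(OC)c(OC)c(OC)c1)[C@@H]2C | intermediate
28 | (1S,2R,5S,6S,7R)-1,3-dimethoxy-6-methyl-8-oxo-5-(prop-2-en-1-yl)-7-(3,4,5-trimethoxyphenyl)bicyclo[3.2.1]oct-3-en-2-yl acetate | C=CC[C@]12C=C(OC)[C@@H](OC(C)=O)[C@](OC)(C1=O)[C@@H](c1cc(OC)c(OC)c(OC)c1)[C@@H]2C | target

**Step count and risks**

Total steps: 15. Longest linear sequence: 15 steps (from 1 and 2 to 28).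

Steps most likely to fail:

1. Step 11 (key step). The carbene may be diverted before the ylide forms (intramolecular cyclopropanation of the enol acetate, 1,2-alkyl shift, azine formation), or the ylide may be quenched by a 1,4-proton shift from C4 before it cycloadds. The fallback builds the two bonds one after the other with known chemistry; it sets out from dialdehyde 18 and comes back at dione 26. Pyrrolidine/AcOH (cat.) should effect the intramolecular aldol of the enolisable aldehyde onto the neopentyl aldehyde (C1 to C8), giving cyclopentanol aldehyde F1; the aldol is reversible and only the epimer with the formyl group cis to the acetate side chain goes on. LiAlH4 reduces aldehyde and ester to triol F2. TEMPO/PhI(OAc)2 oxidises only the two primary alcohols to hydroxy dialdehyde F3. A triazolium carbene catalyst with DBU closes C2–C3 by intramolecular crossed benzoin reaction to acyloin F4. Excess Dess–Martin periodinane gives the trione, present as diosphenol F5, and TMSCHN2/MeOH methylates the enol oxygen to give 26.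

2. Step 4. The dienolate may be arylated at its α-carbon, arylated twice, or with poor facial selectivity. The fallback moves the ketone next to the carbon to be arylated; it sets out from 9 and comes back at 14, replacing steps 4–6. t-BuOOH/DBU gives epoxy ketone F6, Wharton transposition (N2H4·H2O, AcOH) gives allylic alcohol F7, and MnO2 gives transposed enone F8. Its only enolisable position is the future C7, so α'-arylation with 10 (Pd2(dba)3, XPhos, NaOt-Bu, toluene, 70 °C) should give aryl enone F9 with the aryl trans to methyl after equilibration. Luche reduction (axial hydride, equatorial alcohol trans to aryl) then gives 14.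

3. Step 12. Participation of the C2 acetate, proton loss from C2 instead of C4, or hydrolysis to the C3 ketone may spoil the elimination. The fallback makes the enol ether by O-methylation instead; it sets out from 23 and comes back at 26, replacing steps 12–13. K2CO3/MeOH gives hydroxy ketal F10, Dess–Martin periodinane gives keto ketal F11, aqueous HCl/THF hydrolyses the strained ketal to hydroxy diosphenol F12 (which can enolise only towards C4), TMSCHN2/MeOH gives methoxy enone F13, and Dess–Martin oxidation of the C8 alcohol gives 26.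

**Further compounds**

F1 | step 11 | methyl 2-[3-formyl-2-hydroxy-3-methoxy-5-methyl-1-(prop-2-en-1-yl)-4-(3,4,5-trimethoxyphenyl)cyclopentyl]acetate (carbinol centre not defined) | C=CC[C@]1(CC(=O)OC)C(O)[C@@](OC)(C=O)[C@@H](c2cc(OC)c(OC)c(OC)c2)[C@@H]1C
F2 | step 11 | triol from reduction of F1 | C=CC[C@]1(CCO)C(O)[C@@](OC)(CO)[C@@H](c2cc(OC)c(OC)c(OC)c2)[C@@H]1C
F3 | step 11 | hydroxy dialdehyde | C=CC[C@]1(CC=O)C(O)[C@@](OC)(C=O)[C@@H](c2cc(OC)c(OC)c(OC)c2)[C@@H]1C
F4 | step 11 | bicyclic acyloin (2,8-dihydroxy-1-methoxy-bicyclo[3.2.1]octan-3-one core) | C=CC[C@]12CC(=O)C(O)[C@](OC)(C1O)[C@@H](c1cc(OC)c(OC)c(OC)c1)[C@@H]2C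
F5 | step 11 | diosphenol (3-hydroxy-1-methoxy-bicyclo[3.2.1]oct-3-ene-2,8-dione core) | C=CC[C@]12C=C(O)C(=O)[C@](OC)(C1=O)[C@@H](c1cc(OC)c(OC)c(OC)c1)[C@@H]2C
F6 | step 4 | 3,4-epoxide of 9 | O=C1C2OC2C[C@H](C)[C@@]1(CC=C)CC(=O)OC
F7 | step 4 | methyl 2-[4-hydroxy-6-methyl-1-(prop-2-en-1-yl)cyclohex-2-en-1-yl]acetate | OC1C=C[C@](CC=C)(CC(=O)OC)[C@@H](C)C1
F8 | step 4 | methyl 2-[6-methyl-4-oxo-1-(prop-2-en-1-yl)cyclohex-2-en-1-yl]acetate | O=C1C=C[C@](CC=C)(CC(=O)OC)[C@@H](C)C1
F9 | step 4 | methyl 2-[6-methyl-4-oxo-1-(prop-2-en-1-yl)-5-(3,4,5-trimethoxyphenyl)cyclohex-2-en-1-yl]acetate, aryl trans to methyl | O=C1C=C[C@](CC=C)(CC(=O)OC)[C@@H](C)[C@@H]1c1cc(OC)c(OC)c(OC)c1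
F10 | step 12 | deacetylated cycloadduct (2-hydroxy ketal) | C=CC[C@]12C[C@@]3(OC)[C@H](O)[C@](OC)([C@@H]1O3)[C@@H](c1cc(OC)c(OC)c(OC)c1)[C@@H]2C
F11 | step 12 | 2-keto ketal | C=CC[C@]12C[C@@]3(OC)C(=O)[C@](OC)([C@@H]1O3)[C@@H](c1cc(OC)c(OC)c(OC)c1)[C@@H]2C
F12 | step 12 | 8-hydroxy diosphenol | C=CC[C@]12C=C(O)C(=O)[C@](OC)([C@@H]1O)[C@@H](c1cc(OC)c(OC)c(OC)c1)[C@@H]2C
F13 | step 12 | 8-hydroxy-1,3-dimethoxy enone | C=CC[C@]12C=C(OC)C(=O)[C@](OC)([C@@H]1O)[C@@H](c1cc(OC)c(OC)c(OC)c1)[C@@H]2C
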